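## Retrosynthetic overview
1. The last bond made is C3–C1' between ring C and ring B. It comes from a one-pot borylation/Suzuki union of 7-hydroxy-3-iodochromone with a 5-bromo-8-hydroxychromene, with no protecting groups.
2. The key disconnection is the aryl O–CMe2 bond of the dimethylpyran (ring D). It leads back to free 5-bromo-3-methoxycatechol and 3-chloro-3-methylbut-1-yne. Site-selective O-alkylation is followed by Claisen/[1,5]-H/oxa-6π, which re-closes the same C–O bond on the only free ortho carbon.
3. The catechol oxygen that carries ring D replaces an aldehyde carbon, by Dakin oxidation of 5-bromo-o-vanillin.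
4. Ring C is closed through its O1–C2 bond by iodocyclisation of the enaminone of 2,4-dihydroxyacetophenone.
5. Ring order: D onto B and, in parallel, C onto A; the B–C union comes last.

Assumption: the target has no stereocentre, and its only non-aromatic C=C bond is a ring cis-alkene. It is therefore achiral, the structure drawn is the single species to be made, and no step needs stereocontrol.

## Route

Step 1
Reactants: 1 5-bromo-2-hydroxy-3-methoxybenzaldehyde
Product: 2 5-bromo-3-methoxybenzene-1,2-diol
Conditions: 30% aq H2O2 (1.2 equiv), NaOH (1.05 equiv), H2O/THF, N2, 0 °C → rt, 2 h; then 1 M HCl to pH 3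
Reagents that add atoms: hydrogen peroxide, OO
Why: Dakin oxidation, in which hydroperoxide adds to the aldehyde of the ortho-phenoxide, the electron-rich aryl group migrates from carbon to oxygen and the aryl formate is hydrolysed in situ, so C–CHO becomes C–OH at exactly the carbon that must carry the pyran oxygen; the aryl bromide and methyl ether are inert and no stereocentre is formed.

Step 2
Reactants: 2 5-bromo-3-methoxybenzene-1,2-diol, 3 3-chloro-3-methylbut-1-yne (1.1 equiv)
Product: 6 5-bromo-7-methoxy-2,2-dimethyl-2H-chromen-8-ol, via aryl propargyl ether 4 (not isolated), via ortho-quinone methide 5 (not isolated)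
Conditions: CuCl (2 mol %), DBU (1.0 equiv), degassed MeCN, argon, −5 → 0 °C, 6 h; then AcOH (0.2 equiv), sealed tube, 140 °C, 8 h
Reagents that add atoms: none
Why: Proposed new method: site-selective copper-allenylidene mono-O-tert-propargylation of an unprotected, unsymmetrical catechol, merged in one flask with the ring-forming cascade; one equivalent of DBU gives the hydrogen-bonded monoanion at the oxygen that is meta to both Br and OMe (estimated from substituent constants to be the more acidic by roughly 0.5–0.7 pKa units, and the only one with a single ortho substituent), this oxygen attacks the gem-dimethyl terminus of the allenylidene generated from 3 and monovalent copper to make the key aryl O–CMe2 bond of 4, the neighbouring OH flanked on both sides is too hindered for a tertiary electrophile, and once AcOH has removed free base (shutting down copper acetylide re-ionisation and addition of the free OH to the alkyne) heating drives aromatic Claisen rearrangement to the only free ortho carbon, enolisation, [1,5]-H shift to 5 and oxa-6π electrocyclisation, which closes ring D through its C–O bond without forming a stereocentre; the closest known reaction types are the copper-catalysed 1,1-dimethylpropargylation of simple monophenols and the thermal aryl propargyl ether to 2H-chromene rearrangement, neither shown with site control on a free catechol that lacks a conjugating acceptor group, nor as a single-flask process.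

Step 3
Reactants: 7 1-(2,4-dihydroxyphenyl)ethan-1-one
Product: 9 7-hydroxy-3-iodo-4H-chromen-4-one, via enaminone 8 (not isolated)
Conditions: DMF-DMA (1.6 equiv), DME, 80 °C, 3 h; evaporate in the flask; then I2 (1.05 equiv), MeOH, rt, 2 h; aq Na2S2O3 wash
Reagents that add atoms: N,N-dimethylformamide dimethyl acetal, COC(OC)N(C)C; iodine, II
Why: Enaminone condensation followed by iodocyclisation of an ortho-hydroxyaryl enaminone (Gammill-type 3-iodochromone synthesis), in which iodine attacks the enaminone alpha-carbon, the chelated 2-OH adds to the resulting iminium carbon to close ring C through its O1–C2 bond and dimethylamine is expelled, while the moderate temperature and small excess of acetal limit methylation of the 4-OH; no stereocentre is formed.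

Step 4
Reactants: 6 5-bromo-7-methoxy-2,2-dimethyl-2H-chromen-8-ol, 9 7-hydroxy-3-iodo-4H-chromen-4-one (1.1 equiv)
Product: 11 7-hydroxy-3-(8-hydroxy-7-methoxy-2,2-dimethyl-2H-chromen-5-yl)-4H-chromen-4-one, via pinacol boronate 10 (not isolated)
Conditions: 6, B2pin2 (1.1 equiv), Pd(dppf)Cl2 (5 mol %), KOAc (3 equiv), 1,4-dioxane, 90 °C, 4 h; then 9, 2 M aq K3PO4 (5 equiv), 80 °C, 6 h; aq NH4Cl
Reagents that add atoms: bis(pinacolato)diboron, CC1(C)OB(OC1(C)C)B2OC(C)(C)C(C)(C)O2 (its boryl group sits only in 10; none of its atoms remain in 11)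
Why: Miyaura borylation and Suzuki–Miyaura coupling in one pot on a single charge of Pd(dppf)Cl2, where KOAc is too weak to disturb the phenol during borylation, the C–I bond of 9 adds to zerovalent palladium far faster than any residual C–Br bond, and the 7-phenoxide formed in aqueous phosphate lowers the electrophilicity of C2 so the pyranone is not opened; the product is achiral.

## Compound list
1 | 5-bromo-2-hydroxy-3-methoxybenzaldehyde | COc1cc(Br)cc(C=O)c1O | starting material
2 | 5-bromo-3-methoxybenzene-1,2-diol | COc1cc(Br)cc(O)c1O | intermediate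
3 | 3-chloro-3-methylbut-1-yne | C#CC(C)(C)Cl | starting material
4 | 4-bromo-2-methoxy-6-[(2-methylbut-3-yn-2-yl)oxy]phenol | COc1cc(Br)cc(OC(C)(C)C#C)c1O | intermediate
5 | (6E)-5-bromo-2-hydroxy-3-methoxy-6-(3-methylbut-2-en-1-ylidene)cyclohexa-2,4-dien-1-one | CC(C)=C/C=C1\C(=O)C(O)=C(OC)C=C1Br | intermediate
6 | 5-bromo-7-methoxy-2,2-dimethyl-2H-chromen-8-ol | COc1cc(Br)c2c(c1O)OC(C)(C)C=C2 | intermediate
7 | 1-(2,4-dihydroxyphenyl)ethan-1-one | CC(=O)c1ccc(O)cc1O | starting material
8 | (E)-1-(2,4-dihydroxyphenyl)-3-(dimethylamino)prop-2-en-1-one | CN(C)/C=C/C(=O)c1ccc(O)cc1O | intermediate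
9 | 7-hydroxy-3-iodo-4H-chromen-4-one | O=c1c(I)coc2cc(O)ccc12 | intermediate
10 | 7-methoxy-2,2-dimethyl-5-(4,4,5,5-tetramethyl-1,3,2-dioxaborolan-2-yl)-2H-chromen-8-ol | COc1cc(B3OC(C)(C)C(C)(C)O3)c2c(c1O)OC(C)(C)C=C2 | intermediate
11 | 7-hydroxy-3-(8-hydroxy-7-methoxy-2,2-dimethyl-2H-chromen-5-yl)-4H-chromen-4-one | COc1cc(-c2coc3cc(O)ccc3c2=O)c2c(c1O)OC(C)(C)C=C2 | target

## Step count and risks
Total step count: 4. Longest linear sequence: 3 (1 → 2 → 6 → 11).

**Most likely to fail, first: step 2 (the proposed new step).**
- Risks: alkylation at the flanked oxygen or at both oxygens; 6-exo-dig addition of the free OH of 4 to the alkyne, giving a methylene-benzodioxine; copper-mediated oxidation of the catechol.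
- The fallback uses only known chemistry. It sets out from 1 (step 1 is then skipped) and comes back at 6. The two oxygens are told apart by their order of introduction instead of by catalyst control.
- The phenol of 1 is capped with MOMCl/iPr2NEt in CH2Cl2 to give 5-bromo-3-methoxy-2-(methoxymethoxy)benzaldehyde F1. Baeyer–Villiger oxidation with mCPBA in CH2Cl2 gives 5-bromo-3-methoxy-2-(methoxymethoxy)phenyl formate F2. K2CO3/MeOH then frees 5-bromo-3-methoxy-2-(methoxymethoxy)phenol F3, a simple monophenol.
- Standard etherification with 3 (K2CO3, KI, catalytic CuI, acetone, reflux) gives 5-bromo-1-methoxy-2-(methoxymethoxy)-3-[(2-methylbut-3-yn-2-yl)oxy]benzene F4. This ether is isolated and heated in o-xylene at 140 °C to give 5-bromo-7-methoxy-8-(methoxymethoxy)-2,2-dimethyl-2H-chromene F5. Catalytic HCl in MeOH at 50 °C removes the acetal and delivers 6.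

**Second: step 4.**
- Risks: protodeboronation of the electron-rich boronate 10, which carries a para-phenoxide; consumption of 9 by left-over B2pin2; slow coupling or base damage of the unprotected iodochromone.
- The fallback sets out from 6 and 9 and comes back at 11. It gives up the protecting-group-free one-pot process in favour of masked phenols, boron installed by halogen–metal exchange, and an isolated boronate.
- 6 with TBSCl/imidazole in DMF gives tert-butyl[(5-bromo-7-methoxy-2,2-dimethyl-2H-chromen-8-yl)oxy]dimethylsilane F6. Treatment with n-BuLi in THF at −78 °C, then 2-isopropoxy-4,4,5,5-tetramethyl-1,3,2-dioxaborolane, gives tert-butyl{[7-methoxy-2,2-dimethyl-5-(4,4,5,5-tetramethyl-1,3,2-dioxaborolan-2-yl)-2H-chromen-8-yl]oxy}dimethylsilane F7, which is purified.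
- 9 with TBSCl/imidazole in CH2Cl2 gives 7-[(tert-butyldimethylsilyl)oxy]-3-iodo-4H-chromen-4-one F8.
- Coupling of the two with Pd(PPh3)4 and K3PO4 in dioxane/H2O (10:1) at 70 °C gives 7-[(tert-butyldimethylsilyl)oxy]-3-{8-[(tert-butyldimethylsilyl)oxy]-7-methoxy-2,2-dimethyl-2H-chromen-5-yl}-4H-chromen-4-one F9. Partial silyl loss here is harmless. TBAF/AcOH in THF at 0 °C then gives 11.

**Third: step 3.**
- Risks: O-methylation of the acidic 4-OH by DMF-DMA; ring iodination at C8 by the iodine/dimethylamine couple.
- The fallback sets out from 7 and comes back at 9. The non-chelated 4-OH is capped selectively with MOMCl (1.1 equiv) and K2CO3 in acetone to give 1-[2-hydroxy-4-(methoxymethoxy)phenyl]ethan-1-one F10.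
- Neat DMF-DMA at 95 °C gives (E)-3-(dimethylamino)-1-[2-hydroxy-4-(methoxymethoxy)phenyl]prop-2-en-1-one F11. I2 in CHCl3 at rt gives 3-iodo-7-(methoxymethoxy)-4H-chromen-4-one F12. HCl in MeOH at 50 °C releases 9.

## Further compounds
F1 | step 2 | 5-bromo-3-methoxy-2-(methoxymethoxy)benzaldehyde | COCOc1c(OC)cc(Br)cc1C=O
F2 | step 2 | 5-bromo-3-methoxy-2-(methoxymethoxy)phenyl formate | COCOc1c(OC)cc(Br)cc1OC=O
F3 | step 2 | 5-bromo-3-methoxy-2-(methoxymethoxy)phenol | COCOc1c(OC)cc(Br)cc1O
F4 | step 2 | 5-bromo-1-methoxy-2-(methoxymethoxy)-3-[(2-methylbut-3-yn-2-yl)oxy]benzene | COCOc1c(OC)cc(Br)cc1OC(C)(C)C#C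
F5 | step 2 | 5-bromo-7-methoxy-8-(methoxymethoxy)-2,2-dimethyl-2H-chromene | COCOc1c(OC)cc(Br)c2C=CC(C)(C)Oc12
F6 | step 4 | tert-butyl[(5-bromo-7-methoxy-2,2-dimethyl-2H-chromen-8-yl)oxy]dimethylsilane | COc1cc(Br)c2c(c1O[Si](C)(C)C(C)(C)C)OC(C)(C)C=C2
F7 | step 4 | tert-butyl{[7-methoxy-2,2-dimethyl-5-(4,4,5,5-tetramethyl-1,3,2-dioxaborolan-2-yl)-2H-chromen-8-yl]oxy}dimethylsilane | COc1cc(B3OC(C)(C)C(C)(C)O3)c2c(c1O[Si](C)(C)C(C)(C)C)OC(C)(C)C=C2
F8 | step 4 | 7-[(tert-butyldimethylsilyl)oxy]-3-iodo-4H-chromen-4-one | O=c1c(I)coc2cc(O[Si](C)(C)C(C)(C)C)ccc12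
F9 | step 4 | 7-[(tert-butyldimethylsilyl)oxy]-3-{8-[(tert-butyldimethylsilyl)oxy]-7-methoxy-2,2-dimethyl-2H-chromen-5-yl}-4H-chromen-4-one | COc1cc(-c2coc3cc(O[Si](C)(C)C(C)(C)C)ccc3c2=O)c2c(c1O[Si](C)(C)C(C)(C)C)OC(C)(C)C=C2
F10 | step 3 | 1-[2-hydroxy-4-(methoxymethoxy)phenyl]ethan-1-one | COCOc1ccc(C(C)=O)c(O)c1
F11 | step 3 | (E)-3-(dimethylamino)-1-[2-hydroxy-4-(methoxymethoxy)phenyl]prop-2-en-1-one | COCOc1ccc(C(=O)/C=C/N(C)C)c(O)c1
F12 | step 3 | 3-iodo-7-(methoxymethoxy)-4H-chromen-4-one | COCOc1ccc2c(c1)occ(I)c2=O
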